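**Retrosynthetic overview**
- The butenolide arm comes from a B-alkyl Suzuki coupling of a C-9 vinyl diene with 4-bromofuranone. The vinyl group comes from a C-9 enol triflate.
- Ring B (key step) is made by a one-carbon, zinc-carbenoid ring expansion of a cis-fused 2-methylhydrindane-1,3-dione. The ring-enlarged enolate is caught as the triflate, and the cis fusion is fixed while the ring is still five-membered.
- C-10 is set by catalytic asymmetric methyl conjugate addition to a bicyclic ene-dione. Ring A is closed by olefin metathesis.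
- C-4 is set by palladium-catalysed asymmetric allylic alkylation of cyclopentane-1,3-dione with isoprene monoxide.
- Ring order: purchased five-membered ring, then ring A, then ring B by expansion, then the butenolide (purchased ring).

Assumption: the SMILES is read literally, so the decalin is cis-fused (H-5 and the C-20 methyl are both β). Labdane numbering is used for positions.

**Step 1**
Reactants: 1 cyclopentane-1,3-dione; 2 2-ethenyl-2-methyloxirane (racemic)
Product: 4 (3S)-3-ethenyl-3-methyl-2,3,5,6-tetrahydro-4H-cyclopenta[b]furan-4-one, via hydroxy-dione adduct 3 (not isolated)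
Conditions: Pd2(dba)3·CHCl3 (1 mol %), (S,S)-DACH-naphthyl Trost ligand (3 mol %), CH2Cl2, rt; then TsOH·H2O (cat.), 4 Å MS
Reagents that add atoms: none
Why: Palladium-catalysed asymmetric allylic alkylation (dynamic kinetic asymmetric transformation of the racemic vinyl epoxide), in which both epoxide enantiomers pass through interconverting π-allyl complexes of divalent palladium, the liberated alkoxide guides the dione to the tertiary terminus so that the ligand sets quaternary C-4 as S, and acid then closes the primary alcohol onto the enol to give a stable vinylogous ester.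

**Step 2**
Reactants: 4 (3S)-3-ethenyl-3-methyl-2,3,5,6-tetrahydro-4H-cyclopenta[b]furan-4-one
Product: 6 (3S)-3-ethenyl-5-hydroxy-3-methyl-2,3,5,6-tetrahydro-4H-cyclopenta[b]furan-4-one (both C-5 epimers), via lithium enolate 5 (not isolated)
Conditions: LiN(i-Pr)2, THF, −78 °C; 2-(phenylsulfonyl)-3-phenyloxaziridine, −78 °C; H2O
Reagents that add atoms: 2-(phenylsulfonyl)-3-phenyloxaziridine, O=S(=O)(N1OC1c1ccccc1)c1ccccc1
Why: Kinetic α′-deprotonation of the vinylogous ester followed by Davis oxaziridine hydroxylation places oxygen on the future C-9, and the stereorandom carbinol does not matter because it becomes a ketone in step 6.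

**Step 3**
Reactants: 6 (3S)-3-ethenyl-5-hydroxy-3-methyl-2,3,5,6-tetrahydro-4H-cyclopenta[b]furan-4-one; 7 allylmagnesium bromide
Product: 9 4-hydroxy-2-[(2S)-1-hydroxy-2-methylbut-3-en-2-yl]-3-(prop-2-en-1-yl)cyclopent-2-en-1-one, via allyl carbinol 8 (not isolated)
Conditions: 7 (2.5 equiv), THF, −78 → 0 °C; then 1 M HCl, THF, rt
Reagents that add atoms: allylmagnesium bromide (7), C=CC[Mg]Br; water, O
Why: Stork–Danheiser carbonyl transposition, in which 1,2-addition of the Grignard reagent to the vinylogous ester carbonyl (future C-10) and acid-induced ionisation and hydrolysis of the enol ether release the C-6 enone and the C-19 alcohol without touching C-4.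

**Step 4**
Reactants: 9 4-hydroxy-2-[(2S)-1-hydroxy-2-methylbut-3-en-2-yl]-3-(prop-2-en-1-yl)cyclopent-2-en-1-one; 10 acetyl chloride
Product: 11 (2S)-2-[3-hydroxy-5-oxo-2-(prop-2-en-1-yl)cyclopent-1-en-1-yl]-2-methylbut-3-en-1-yl acetate
Conditions: 10 (1.05 equiv), 2,4,6-collidine, CH2Cl2, −78 °C
Reagents that add atoms: acetyl chloride (10), CC(=O)Cl
Why: Chemoselective acylation, because at low temperature with a hindered pyridine base the primary alcohol is esterified much faster than the secondary allylic one, which installs the acetate of the target early so that no protecting group is needed.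

**Step 5**
Reactants: 11 (2S)-2-[3-hydroxy-5-oxo-2-(prop-2-en-1-yl)cyclopent-1-en-1-yl]-2-methylbut-3-en-1-yl acetate
Product: 12 [(4S)-1-hydroxy-4-methyl-3-oxo-2,3,4,7-tetrahydro-1H-inden-4-yl]methyl acetate
Conditions: second-generation Grubbs catalyst (3 mol %), CH2Cl2, 40 °C
Reagents that add atoms: none
Why: Ring-closing olefin metathesis of the allyl and vinyl groups closes ring A as a cyclohexa-1,4-diene that cannot aromatise because C-4 is quaternary.

**Step 6**
Reactants: 12 [(4S)-1-hydroxy-4-methyl-3-oxo-2,3,4,7-tetrahydro-1H-inden-4-yl]methyl acetate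
Product: 13 [(4S)-4-methyl-1,3-dioxo-2,3,4,7-tetrahydro-1H-inden-4-yl]methyl acetate
Conditions: MnO2 (15 equiv), CH2Cl2, rt
Reagents that add atoms: none
Why: Allylic alcohol oxidation with MnO2 gives the cyclopentene-1,3-dione, which erases the stereorandom carbinol and doubly activates the C-5/C-10 double bond.

**Step 7**
Reactants: 13 [(4S)-4-methyl-1,3-dioxo-2,3,4,7-tetrahydro-1H-inden-4-yl]methyl acetate; 14 trimethylaluminium
Product: 16 [(3aR,4S,7aS)-4,7a-dimethyl-1,3-dioxo-2,3,3a,4,7,7a-hexahydro-1H-inden-4-yl]methyl acetate, via dimethylaluminium enolate 15 (not isolated)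
Conditions: AlMe3 (2 equiv), Cu(OTf)2 (5 mol %), (S,R,R)-BINOL-derived phosphoramidite (10 mol %), Et2O, −30 °C; H2O
Reagents that add atoms: trimethylaluminium (14), C[Al](C)C
Why: Copper-catalysed asymmetric conjugate addition, in which methyl goes to C-10 (the alkene terminus away from neopentyl C-4), the chiral monovalent copper complex formed in situ dictates β-face delivery because the nearly flat substrate has little bias of its own, and the epimerisable C-5 settles as the more stable cis-hydrindanedione (H-5 β).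

**Step 8**
Reactants: 16 [(3aR,4S,7aS)-4,7a-dimethyl-1,3-dioxo-2,3,3a,4,7,7a-hexahydro-1H-inden-4-yl]methyl acetate; 17 formaldehyde
Product: 19 [(3aR,4S,7aS)-2,4,7a-trimethyl-1,3-dioxo-2,3,3a,4,7,7a-hexahydro-1H-inden-4-yl]methyl acetate (enolisable at C-2), via methylidene dione 18 (not isolated)
Conditions: aq. HCHO, Hantzsch ester (1.1 equiv), L-proline (20 mol %), CH2Cl2, rt
Reagents that add atoms: formaldehyde (17), C=O
Why: Organocatalytic three-component reductive alkylation (Knoevenagel condensation, then Hantzsch-ester transfer hydrogenation) gives only C-methylation of the 1,3-dione, and the new centre (C-8) is enolisable and later becomes sp2.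

**Step 9**
Reactants: 19 [(3aR,4S,7aS)-2,4,7a-trimethyl-1,3-dioxo-2,3,3a,4,7,7a-hexahydro-1H-inden-4-yl]methyl acetate; 20 diiodomethane
Product: 24 [(1S,4aS,8aR)-1,4a,6-trimethyl-8-oxo-5-(trifluoromethylsulfonyloxy)-1,4,4a,7,8,8a-hexahydronaphthalen-1-yl]methyl acetate, via ethylzinc enolate 21 (not isolated), via zinc cyclopropanolate 22 (not isolated), via ring-enlarged zinc enolate 23 (not isolated)
Conditions: Et2Zn (2.5 equiv), CH2I2 (1.3 equiv), CH2Cl2, 0 °C, 20 min; then PhNTf2 (1.5 equiv), DMPU, 0 °C → rt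
Reagents that add atoms: diiodomethane (20), ICI; N-phenylbis(trifluoromethanesulfonimide), O=S(=O)(N(c1ccccc1)S(=O)(=O)C(F)(F)F)C(F)(F)F
Why: Proposed new method: Et2Zn turns the enolic dione into its zinc enolate, EtZnCH2I alkylates C-8, the resulting CH2–Zn carbon closes onto the C-6 carbonyl (flanked by a methine) rather than the neopentyl C-9 carbonyl, and the donor–acceptor cyclopropanolate breaks its C-6/C-8 bond, so CH2 (C-7) is inserted, ring B becomes six-membered with C-5 and C-10 untouched, and the only enolate present (O–C-9=C-8) is O-sulfonylated to a regiodefined tetrasubstituted enol triflate that the free 1,4-diketone could not give selectively; the closest known reaction type is the zinc-carbenoid chain extension of β-dicarbonyl compounds (Zercher homologation) with tandem electrophile capture, not yet used as a ring expansion of a cyclic 2-alkyl-1,3-diketone or with a triflating agent.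

**Step 10**
Reactants: 24 [(1S,4aS,8aR)-1,4a,6-trimethyl-8-oxo-5-(trifluoromethylsulfonyloxy)-1,4,4a,7,8,8a-hexahydronaphthalen-1-yl]methyl acetate
Product: 25 [(1S,4aS,8aR)-1,4a,6-trimethyl-3,8-dioxo-5-(trifluoromethylsulfonyloxy)-1,2,3,4,4a,7,8,8a-octahydronaphthalen-1-yl]methyl acetate
Conditions: Pd(Quinox)Cl2 (5 mol %), AgSbF6 (12 mol %), aq. t-BuOOH, CH2Cl2, 0 °C → rt
Reagents that add atoms: tert-butyl hydroperoxide, CC(C)(C)OO
Why: Wacker-type oxidation of an internal alkene with a cationic divalent palladium catalyst delivers oxygen to C-2, the alkene carbon remote from quaternary C-4 and from the electron-withdrawing acetoxymethyl group, under near-neutral conditions that leave C-5 and the electron-poor enol triflate alone.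

**Step 11**
Reactants: 25 [(1S,4aS,8aR)-1,4a,6-trimethyl-3,8-dioxo-5-(trifluoromethylsulfonyloxy)-1,2,3,4,4a,7,8,8a-octahydronaphthalen-1-yl]methyl acetate
Product: 26 [(1S,3S,4aS,8S,8aR)-3,8-dihydroxy-1,4a,6-trimethyl-5-(trifluoromethylsulfonyloxy)-1,2,3,4,4a,7,8,8a-octahydronaphthalen-1-yl]methyl acetate
Conditions: LiBH(s-Bu)3 (2.4 equiv), THF, −78 °C; H2O
Reagents that add atoms: none
Why: Diastereoselective ketone reduction with a bulky trialkylborohydride, which reaches both carbonyl groups from the convex β-face of the cis-decalin (the face of H-5 and C-20) and so gives the 2α- and 6α-alcohols, while the hindered neopentyl acetate survives at −78 °C.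

**Step 12**
Reactants: 26 [(1S,3S,4aS,8S,8aR)-3,8-dihydroxy-1,4a,6-trimethyl-5-(trifluoromethylsulfonyloxy)-1,2,3,4,4a,7,8,8a-octahydronaphthalen-1-yl]methyl acetate; 27 potassium vinyltrifluoroborate
Product: 28 [(1S,3R,4aS,8S,8aS)-5-ethenyl-3,8-dihydroxy-1,4a,6-trimethyl-1,2,3,4,4a,7,8,8a-octahydronaphthalen-1-yl]methyl acetate
Conditions: PdCl2(dppf)·CH2Cl2 (5 mol %), Cs2CO3 (3 equiv), THF/H2O 9:1, 55 °C
Reagents that add atoms: potassium vinyltrifluoroborate (27), C=C[B-](F)(F)F.[K+]
Why: Suzuki–Miyaura vinylation of the enol triflate forms the C-9/C-11 bond with retention of the tetrasubstituted double bond and tolerates free alcohols (the descriptors at C-2 and C-5 change by priority only).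

**Step 13**
Reactants: 28 [(1S,3R,4aS,8S,8aS)-5-ethenyl-3,8-dihydroxy-1,4a,6-trimethyl-1,2,3,4,4a,7,8,8a-octahydronaphthalen-1-yl]methyl acetate; 29 4-bromofuran-2(5H)-one
Product: 31 CNP0201970.1, [(1S,3R,4aS,8S,8aS)-3,8-dihydroxy-1,4a,6-trimethyl-5-[2-(5-oxo-2,5-dihydrofuran-3-yl)ethyl]-1,2,3,4,4a,7,8,8a-octahydronaphthalen-1-yl]methyl acetate, via B-alkyl borane 30 (not isolated)
Conditions: 9-BBN (3.3 equiv), THF, 0 °C → rt; then 29, PdCl2(dppf)·CH2Cl2 (5 mol %), AsPh3, Cs2CO3, DMF/H2O, rt
Reagents that add atoms: 4-bromofuran-2(5H)-one (29), O=C1C=C(Br)CO1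
Why: 9-BBN hydroborates only the terminal vinyl carbon of the diene (the tetrasubstituted alkene is inert and the alcohols are masked for the moment as borinates), and the B-alkyl Suzuki–Miyaura coupling joins C-12 to C-13 of the intact butenolide under mild base.

**Compound list**
1 | cyclopentane-1,3-dione | O=C1CCC(=O)C1 | starting material
2 | 2-ethenyl-2-methyloxirane | C=CC1(C)CO1 | starting material
3 | 2-[(2S)-1-hydroxy-2-methylbut-3-en-2-yl]cyclopentane-1,3-dione | OC[C@@](C)(C=C)C1C(=O)CCC1=O | intermediate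
4 | (3S)-3-ethenyl-3-methyl-2,3,5,6-tetrahydro-4H-cyclopenta[b]furan-4-one | C=C[C@]1(C)COC2=C1C(=O)CC2 | intermediate
5 | lithium enolate of 4 | C=C[C@]1(C)COC2=C1C(O[Li])=CC2 | intermediate
6 | (3S)-3-ethenyl-5-hydroxy-3-methyl-2,3,5,6-tetrahydro-4H-cyclopenta[b]furan-4-one | C=C[C@]1(C)COC2=C1C(=O)C(O)C2 | intermediate
7 | allylmagnesium bromide | C=CC[Mg]Br | starting material
8 | (3S)-3-ethenyl-3-methyl-4-(prop-2-en-1-yl)-2,3,5,6-tetrahydro-4H-cyclopenta[b]furan-4,5-diol | C=CCC1(O)C(O)CC2=C1[C@](C)(C=C)CO2 | intermediate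
9 | 4-hydroxy-2-[(2S)-1-hydroxy-2-methylbut-3-en-2-yl]-3-(prop-2-en-1-yl)cyclopent-2-en-1-one | OC[C@@](C)(C=C)C1=C(CC=C)C(O)CC1=O | intermediate
10 | acetyl chloride | CC(=O)Cl | starting material
11 | (2S)-2-[3-hydroxy-5-oxo-2-(prop-2-en-1-yl)cyclopent-1-en-1-yl]-2-methylbut-3-en-1-yl acetate | CC(=O)OC[C@@](C)(C=C)C1=C(CC=C)C(O)CC1=O | intermediate
12 | [(4S)-1-hydroxy-4-methyl-3-oxo-2,3,4,7-tetrahydro-1H-inden-4-yl]methyl acetate | CC(=O)OC[C@@]1(C)C=CCC2=C1C(=O)CC2O | intermediate
13 | [(4S)-4-methyl-1,3-dioxo-2,3,4,7-tetrahydro-1H-inden-4-yl]methyl acetate | CC(=O)OC[C@@]1(C)C=CCC2=C1C(=O)CC2=O | intermediate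
14 | trimethylaluminium | C[Al](C)C | starting material
15 | dimethylaluminium enolate (O on C-6, C-5=C-6) | CC(=O)OC[C@@]1(C)C=CC[C@]2(C)C(=O)CC(O[Al](C)C)=C12 | intermediate
16 | [(3aR,4S,7aS)-4,7a-dimethyl-1,3-dioxo-2,3,3a,4,7,7a-hexahydro-1H-inden-4-yl]methyl acetate | CC(=O)OC[C@@]1(C)C=CC[C@]2(C)C(=O)CC(=O)[C@H]12 | intermediate
17 | formaldehyde | C=O | starting material
18 | 2-methylidene derivative of 16 | CC(=O)OC[C@@]1(C)C=CC[C@]2(C)C(=O)C(=C)C(=O)[C@H]12 | intermediate
19 | [(3aR,4S,7aS)-2,4,7a-trimethyl-1,3-dioxo-2,3,3a,4,7,7a-hexahydro-1H-inden-4-yl]methyl acetate | CC(=O)OC[C@@]1(C)C=CC[C@]2(C)C(=O)C(C)C(=O)[C@H]12 | intermediate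
20 | diiodomethane | ICI | starting material
21 | ethylzinc enolate of 19 | CC(=O)OC[C@@]1(C)C=CC[C@]2(C)C(=O)C(C)=C(O[Zn]CC)[C@H]12 | intermediate
22 | ethylzinc cyclopropanolate (C-6/C-7/C-8 three-membered ring) | CC(=O)OC[C@@]1(C)C=CC[C@]2(C)C(=O)C3(C)CC3(O[Zn]CC)[C@H]12 | intermediate
23 | ring-enlarged ethylzinc enolate (O on C-9, C-8=C-9) | CC(=O)OC[C@@]1(C)C=CC[C@]2(C)C(O[Zn]CC)=C(C)CC(=O)[C@H]12 | intermediate
24 | [(1S,4aS,8aR)-1,4a,6-trimethyl-8-oxo-5-(trifluoromethylsulfonyloxy)-1,4,4a,7,8,8a-hexahydronaphthalen-1-yl]methyl acetate | CC(=O)OC[C@@]1(C)C=CC[C@]2(C)C(OS(=O)(=O)C(F)(F)F)=C(C)CC(=O)[C@H]12 | intermediate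
25 | [(1S,4aS,8aR)-1,4a,6-trimethyl-3,8-dioxo-5-(trifluoromethylsulfonyloxy)-1,2,3,4,4a,7,8,8a-octahydronaphthalen-1-yl]methyl acetate | CC(=O)OC[C@@]1(C)CC(=O)C[C@]2(C)C(OS(=O)(=O)C(F)(F)F)=C(C)CC(=O)[C@H]12 | intermediate
26 | [(1S,3S,4aS,8S,8aR)-3,8-dihydroxy-1,4a,6-trimethyl-5-(trifluoromethylsulfonyloxy)-1,2,3,4,4a,7,8,8a-octahydronaphthalen-1-yl]methyl acetate | CC(=O)OC[C@@]1(C)C[C@H](O)C[C@]2(C)C(OS(=O)(=O)C(F)(F)F)=C(C)C[C@H](O)[C@H]12 | intermediate
27 | potassium vinyltrifluoroborate | C=C[B-](F)(F)F.[K+] | starting material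
28 | [(1S,3R,4aS,8S,8aS)-5-ethenyl-3,8-dihydroxy-1,4a,6-trimethyl-1,2,3,4,4a,7,8,8a-octahydronaphthalen-1-yl]methyl acetate | CC(=O)OC[C@@]1(C)C[C@H](O)C[C@]2(C)C(C=C)=C(C)C[C@H](O)[C@H]12 | intermediate
29 | 4-bromofuran-2(5H)-one | O=C1C=C(Br)CO1 | starting material
30 | C-12 B-alkyl-9-BBN of 28 (both alcohols as 9-BBN borinates) | CC(=O)OC[C@@]1(C)C[C@H](OB3C4CCCC3CCC4)C[C@]2(C)C(CCB3C4CCCC3CCC4)=C(C)C[C@H](OB3C4CCCC3CCC4)[C@H]12 | intermediate
31 | CNP0201970.1 | CC(=O)OC[C@@]1(C)C[C@H](O)C[C@]2(C)C(CCC3=CC(=O)OC3)=C(C)C[C@H](O)[C@H]12 | target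

**Total step count:** 13. **Longest linear sequence:** 13. No protecting group is used.

**Three steps most likely to fail**

Step 9 (the new reaction).
- Risks: closure onto the wrong carbonyl, cyclopropanation of the ring A alkene, and slow O-sulfonylation of a zinc enolate.
- Fallback: known donor–acceptor cyclopropane chemistry, setting out from 19 and coming back at 24. TBSOTf/Et3N silylates the less hindered C-6 oxygen to give the C-6 silyl enol ether F1. Et2Zn/CH2I2 cyclopropanates this electron-rich double bond to the siloxycyclopropyl ketone F2, which is purified. CsF in the presence of PhNTf2 then opens the three-membered ring to the C-9 enolate, which is sulfonylated to 24.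

Step 7.
- Risks: a tetrasubstituted ene-dione is outside the usual scope of asymmetric conjugate addition, it can be reduced instead of alkylated, and its C-1 protons are acidic.
- Fallback: setting out from 6 and coming back at 16, the two carbon groups on C-10 are introduced in the reverse order, so the quaternary centre is made by a Lewis-acid Hosomi–Sakurai reaction. MeLi adds to 6 to give the methyl carbinol F3. 1 M HCl transposes it to the methyl enone diol F4. AcCl/collidine gives the primary acetate F5. MnO2 gives the monocyclic ene-dione F6. Allyltrimethylsilane/TiCl4 adds allyl to C-10 on the side away from the acetoxymethyl arm to give the allyl dione F7 (C-10 epimers are separable). Second-generation Grubbs catalyst then closes ring A to 16.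

Step 11.
- Risks: each face of the C-2 carbonyl carries two carbon substituents at C-4 and C-10, so the facial bias may be small. The C-6 ketone may also epimerise C-5.
- Fallback: setting out from 25 and coming back at 26, the C-19 oxygen is used as an internal hydride carrier. K2CO3/MeOH gives the hydroxy diketone F8. Me4NBH(OAc)3 binds the β-oriented C-19 alcohol and delivers hydride to the β-face of C-2 to give the 2α-alcohol F9. LiBH(s-Bu)3 reduces the remaining C-6 ketone to the triol F10. AcCl/collidine at −78 °C then acetylates only the primary alcohol to give 26.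

**Further compounds**
F1 | step 9 | C-6 tert-butyldimethylsilyl enol ether of 19 | CC(=O)OC[C@@]1(C)C=CC[C@]2(C)C(=O)C(C)=C(O[Si](C)(C)C(C)(C)C)[C@H]12
F2 | step 9 | siloxycyclopropyl ketone (CH2 bridging C-6 and C-8) | CC(=O)OC[C@@]1(C)C=CC[C@]2(C)C(=O)C3(C)CC3(O[Si](C)(C)C(C)(C)C)[C@H]12
F3 | step 7 | (3S)-3-ethenyl-3,4-dimethyl-2,3,5,6-tetrahydro-4H-cyclopenta[b]furan-4,5-diol | CC1(O)C(O)CC2=C1[C@](C)(C=C)CO2
F4 | step 7 | 4-hydroxy-2-[(2S)-1-hydroxy-2-methylbut-3-en-2-yl]-3-methylcyclopent-2-en-1-one | OC[C@@](C)(C=C)C1=C(C)C(O)CC1=O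
F5 | step 7 | (2S)-2-(3-hydroxy-2-methyl-5-oxocyclopent-1-en-1-yl)-2-methylbut-3-en-1-yl acetate | CC(=O)OC[C@@](C)(C=C)C1=C(C)C(O)CC1=O
F6 | step 7 | (2S)-2-methyl-2-(2-methyl-3,5-dioxocyclopent-1-en-1-yl)but-3-en-1-yl acetate | CC(=O)OC[C@@](C)(C=C)C1=C(C)C(=O)CC1=O
F7 | step 7 | (2S)-2-methyl-2-[2-methyl-3,5-dioxo-2-(prop-2-en-1-yl)cyclopentyl]but-3-en-1-yl acetate (ring centres as in 16) | CC(=O)OC[C@@](C)(C=C)[C@H]1C(=O)CC(=O)[C@@]1(C)CC=C
F8 | step 11 | 19-hydroxy analogue of 25 | OC[C@@]1(C)CC(=O)C[C@]2(C)C(OS(=O)(=O)C(F)(F)F)=C(C)CC(=O)[C@H]12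
F9 | step 11 | 2α,19-dihydroxy-6-ketone | OC[C@@]1(C)C[C@H](O)C[C@]2(C)C(OS(=O)(=O)C(F)(F)F)=C(C)CC(=O)[C@H]12
F10 | step 11 | 2α,6α,19-triol | OC[C@@]1(C)C[C@H](O)C[C@]2(C)C(OS(=O)(=O)C(F)(F)F)=C(C)C[C@H](O)[C@H]12
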